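Everything rests on disconnecting the C3=C4 bond of the oxygen heterocycle (ring B) at the 2H-chromene oxidation level. The key step exploits the fact that O1, the quaternary C2 with its methyl group, C3 and the six-carbon side chain are all present in (R)-linalool, whose carbinol carbon becomes C2, so only the link from C3 to C4 on the arene (ring A) is missing. After SNAr etherification of a fluorobenzaldehyde and methylenation, one ring-closing metathesis joins the linalyl vinyl carbon to the styrene carbon and closes ring B without touching C2. The precursor is an aryl linalyl ether bearing an ortho vinyl group, the bromide and a MOM-protected phenol; hydration, benzylic oxidation and deprotection finish.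

Key step: step 5

Assumption: (R)-linalool of high enantiomeric purity is used; its carbinol centre becomes C2 with no bond to it made or broken, so the enantiomeric purity of the target can only equal that of the linalool.

Step 1
Reactants: 1 4-bromo-2-fluoro-5-methoxybenzaldehyde
Product: 3 4-bromo-2-fluoro-5-hydroxybenzaldehyde, via aryloxydibromoborane 2 (not isolated)
Conditions: BBr3, CH2Cl2, −78 °C → 0 °C; then H2O
Reagents that add atoms: none
Why: Lewis-acid cleavage of an aryl methyl ether (BBr3 demethylation), in which bromide attacks the methyl group of the boron-complexed ether while the formyl group, the aryl fluoride and the aryl bromide are left alone at low temperature, and water then hydrolyses the aryloxyborane to the phenol.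

Step 2
Reactants: 3 4-bromo-2-fluoro-5-hydroxybenzaldehyde
Product: 4 4-bromo-2-fluoro-5-(methoxymethoxy)benzaldehyde
Conditions: MOMCl, i-Pr2NEt, CH2Cl2, 0 °C → rt
Reagents that add atoms: chloromethyl methyl ether (MOMCl), COCCl
Why: Williamson-type O-alkylation of the phenol with the reactive α-chloro ether should give the MOM acetal, which is stable to the alkoxide, ylide, carbene, radical and oxidation steps ahead and leaves under mild acid at the end.

Step 3
Reactants: 4 4-bromo-2-fluoro-5-(methoxymethoxy)benzaldehyde, 5 (R)-(−)-linalool
Product: 7 4-bromo-2-{[(3R)-3,7-dimethylocta-1,6-dien-3-yl]oxy}-5-(methoxymethoxy)benzaldehyde, via potassium linaloolate 6 (not isolated)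
Conditions: 5 (1.3 equiv), KN(SiMe3)2 (1.2 equiv), THF, 0 °C; then 4, 0 °C → rt
Reagents that add atoms: none
Why: Nucleophilic aromatic substitution (SNAr, addition–elimination) in which the preformed tertiary alkoxide adds at the carbon ortho to the activating formyl group and fluoride, a far better leaving group in this mechanism than the bromide para to the formyl group, departs; the alkoxide has no carbinol hydrogen and so cannot reduce the aldehyde, and since the C–O bond of linalool is never broken the (R) centre is carried over unchanged.

Step 4
Reactants: 7 4-bromo-2-{[(3R)-3,7-dimethylocta-1,6-dien-3-yl]oxy}-5-(methoxymethoxy)benzaldehyde, 8 methyltriphenylphosphonium bromide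
Product: 10 1-bromo-4-ethenyl-5-{[(3R)-3,7-dimethylocta-1,6-dien-3-yl]oxy}-2-(methoxymethoxy)benzene, via methylidenetriphenylphosphorane 9 (not isolated)
Conditions: 8, KOt-Bu, THF, 0 °C; then 7, 0 °C → rt
Reagents that add atoms: none
Why: Wittig methylenation with the non-stabilised ylide should convert the ortho-alkoxybenzaldehyde into the styrene under basic conditions at or below room temperature, which spare the acid- and heat-sensitive tertiary allyl aryl ether (no ionisation, no Claisen rearrangement), the MOM group and the stereocentre.

Step 5
Reactants: 10 1-bromo-4-ethenyl-5-{[(3R)-3,7-dimethylocta-1,6-dien-3-yl]oxy}-2-(methoxymethoxy)benzene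
Product: 11 (2R)-7-bromo-6-(methoxymethoxy)-2-methyl-2-(4-methylpent-3-en-1-yl)-2H-chromene
Conditions: second-generation Grubbs catalyst (H2IMes)(PCy3)Cl2Ru=CHPh (5 mol%), CH2Cl2 (0.005 M), 40 °C, Ar sparge, dark
Reagents that add atoms: none
Why: Ring-closing olefin metathesis by the [2+2] cycloaddition/cycloreversion mechanism: the ruthenium alkylidene exchanges first onto the unhindered styrene terminus, the resulting aryl carbene adds to the linalyl vinyl group held beside it, and collapse of the ruthenacyclobutane releases the C3=C4 alkene while ethene escapes and drives the reaction. The closest known reaction type is the ring-closing metathesis of 2-vinylaryl allyl ethers to 2H-chromenes. Ring B closes as a six-membered ring by intramolecular alkene–alkene metathesis between two terminal vinyl groups fixed ortho to each other on ring A, helped by the fully substituted C2 (gem-disubstituent effect). No stereocentre is formed; C2 keeps the (R) configuration of linalool because none of its four bonds takes part, and light and heat are avoided so that neither reversible electrocyclic opening of the O1–C2 bond nor aromatic Claisen rearrangement can intervene. The selectivity needed is chemoselectivity for the two monosubstituted alkenes over the trisubstituted side-chain alkene, whose engagement would expel 2-methylpropene and close a cyclopentene; it should be secured by the much faster loading of the catalyst on the styrene, by the absence of a free allylic hydroxyl group that would speed the five-ring pathway, and by working dilute at 40 °C.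

Step 6
Reactants: 11 (2R)-7-bromo-6-(methoxymethoxy)-2-methyl-2-(4-methylpent-3-en-1-yl)-2H-chromene
Product: 13 (2R)-7-bromo-2-(4-hydroxy-4-methylpentyl)-6-(methoxymethoxy)-2-methyl-3,4-dihydro-2H-chromen-4-ol (C4 epimers), via bis-hydroperoxide 12 (not isolated)
Conditions: Mn(dpm)3 (10 mol%), PhSiH3, O2 (1 atm), i-PrOH/CH2Cl2, 0 °C → rt; then PPh3
Reagents that add atoms: dioxygen, O=O
Why: Mukaiyama-type hydration (hydrogen-atom transfer from a manganese hydride made from tris(dipivaloylmethanato)manganese and the silane, then capture of the carbon radical by O2) should place hydrogen on C3 and on the less substituted side-chain alkene carbon, oxygenate the benzylic C4 radical and the tertiary side-chain radical, and after PPh3 reduction of the hydroperoxides give both Markovnikov alcohols in one operation with the aryl bromide and MOM ether untouched; the new C4 centre forms without control as an epimer mixture that step 7 erases, any C4 ketone formed directly converges there as well, and C2 is not involved.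

Step 7
Reactants: 13 (2R)-7-bromo-2-(4-hydroxy-4-methylpentyl)-6-(methoxymethoxy)-2-methyl-3,4-dihydro-2H-chromen-4-ol (C4 epimers)
Product: 14 (2R)-7-bromo-2-(4-hydroxy-4-methylpentyl)-6-(methoxymethoxy)-2-methyl-2,3-dihydro-4H-chromen-4-one
Conditions: Dess–Martin periodinane, CH2Cl2, 0 °C → rt
Reagents that add atoms: none
Why: Dess–Martin oxidation should convert the secondary benzylic alcohol into the aryl ketone under neutral, non-basic conditions that cannot trigger retro-oxa-Michael opening (and thus scrambling) at C2, while the tertiary alcohol cannot be oxidised.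

Step 8
Reactants: 14 (2R)-7-bromo-2-(4-hydroxy-4-methylpentyl)-6-(methoxymethoxy)-2-methyl-2,3-dihydro-4H-chromen-4-one
Product: 15 (2R)-7-bromo-6-hydroxy-2-(4-hydroxy-4-methylpentyl)-2-methyl-2,3-dihydro-4H-chromen-4-one
Conditions: 3 M aq HCl, THF, rt → 40 °C
Reagents that add atoms: none
Why: Acid-catalysed acetal hydrolysis should remove the phenolic MOM group under mild conditions; in the water-rich medium the tertiary alcohol can only return to itself if it ionises, dilute acid does not open the 2,2-disubstituted chromanone, and the phenol is freed only now because a free 6-hydroxychroman would act as a radical trap in step 6.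

Compound list
1 | 4-bromo-2-fluoro-5-methoxybenzaldehyde | COc1cc(C=O)c(F)cc1Br | starting material
2 | dibromo(2-bromo-4-fluoro-5-formylphenoxy)borane (formed in the flask) | O=Cc1cc(OB(Br)Br)c(Br)cc1F | intermediate
3 | 4-bromo-2-fluoro-5-hydroxybenzaldehyde | O=Cc1cc(O)c(Br)cc1F | intermediate
4 | 4-bromo-2-fluoro-5-(methoxymethoxy)benzaldehyde | COCOc1cc(C=O)c(F)cc1Br | intermediate
5 | (R)-(−)-linalool, (3R)-3,7-dimethylocta-1,6-dien-3-ol | C=C[C@](C)(O)CCC=C(C)C | starting material
6 | potassium (3R)-3,7-dimethylocta-1,6-dien-3-olate (formed in the flask) | C=C[C@](C)([O-])CCC=C(C)C.[K+] | intermediate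
7 | 4-bromo-2-{[(3R)-3,7-dimethylocta-1,6-dien-3-yl]oxy}-5-(methoxymethoxy)benzaldehyde | CC(C)=CCC[C@](C)(C=C)Oc1cc(Br)c(OCOC)cc1C=O | intermediate
8 | methyltriphenylphosphonium bromide | C[P+](c1ccccc1)(c1ccccc1)c1ccccc1.[Br-] | starting material
9 | methylidenetriphenylphosphorane (formed in the flask) | C=P(c1ccccc1)(c1ccccc1)c1ccccc1 | intermediate
10 | 1-bromo-4-ethenyl-5-{[(3R)-3,7-dimethylocta-1,6-dien-3-yl]oxy}-2-(methoxymethoxy)benzene | CC(C)=CCC[C@](C)(C=C)Oc1cc(Br)c(OCOC)cc1C=C | intermediate
11 | (2R)-7-bromo-6-(methoxymethoxy)-2-methyl-2-(4-methylpent-3-en-1-yl)-2H-chromene | CC(C)=CCC[C@]1(C)C=Cc2cc(OCOC)c(Br)cc2O1 | intermediate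
12 | (2R)-7-bromo-4-hydroperoxy-2-(4-hydroperoxy-4-methylpentyl)-6-(methoxymethoxy)-2-methyl-3,4-dihydro-2H-chromene (C4 epimers; formed in the flask) | CC(C)(OO)CCC[C@]1(C)CC(OO)c2cc(OCOC)c(Br)cc2O1 | intermediate
13 | (2R)-7-bromo-2-(4-hydroxy-4-methylpentyl)-6-(methoxymethoxy)-2-methyl-3,4-dihydro-2H-chromen-4-ol (C4 epimers) | CC(C)(O)CCC[C@]1(C)CC(O)c2cc(OCOC)c(Br)cc2O1 | intermediate
14 | (2R)-7-bromo-2-(4-hydroxy-4-methylpentyl)-6-(methoxymethoxy)-2-methyl-2,3-dihydro-4H-chromen-4-one | CC(C)(O)CCC[C@]1(C)CC(=O)c2cc(OCOC)c(Br)cc2O1 | intermediate
15 | (2R)-7-bromo-6-hydroxy-2-(4-hydroxy-4-methylpentyl)-2-methyl-2,3-dihydro-4H-chromen-4-one | CC(C)(O)CCC[C@]1(C)CC(=O)c2cc(O)c(Br)cc2O1 | target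

Total step count: 8
Longest linear sequence: 8 steps (1 → 15); linalool 5 and phosphonium salt 8 enter without steps of their own.

Steps most likely to fail

Step 5. The metathesis may engage the trisubstituted side-chain alkene, with loss of 2-methylpropene and five-membered ring closure onto the linalyl vinyl group, in competition with the six-membered closure. The fallback removes that alkene before the ring closure and sets out from 10. mCPBA (1.0 equiv, NaHCO3, CH2Cl2, 0 °C) should epoxidise the electron-rich trisubstituted alkene selectively to 1-bromo-5-{[(3R)-5-(3,3-dimethyloxiran-2-yl)-3-methylpent-1-en-3-yl]oxy}-4-ethenyl-2-(methoxymethoxy)benzene F4. With only the two vinyl groups left, the same ruthenium catalyst should close ring B to (2R)-7-bromo-2-[2-(3,3-dimethyloxiran-2-yl)ethyl]-6-(methoxymethoxy)-2-methyl-2H-chromene F5. LiBHEt3 in THF at 0 °C delivers hydride to the less substituted oxirane carbon and should give 5-[(2R)-7-bromo-6-(methoxymethoxy)-2-methyl-2H-chromen-2-yl]-2-methylpentan-2-ol F6. Hydration of the remaining C3=C4 alkene under the conditions of step 6 passes through the C4 hydroperoxide 5-[(2R)-7-bromo-4-hydroperoxy-6-(methoxymethoxy)-2-methyl-3,4-dihydro-2H-chromen-2-yl]-2-methylpentan-2-ol F7, which PPh3 reduces in the flask, and the route is rejoined at 13.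

Step 3. The hindered alkoxide may add too slowly to a ring deactivated by the acetal oxygen para to the fluoride, so that base-induced consumption of the formyl group outruns the substitution. The fallback replaces the formyl group by a cyano group for the etherification and sets out from 4. I2 and aqueous NH3 in THF at rt should give 4-bromo-2-fluoro-5-(methoxymethoxy)benzonitrile F1, whose cyano group activates the fluoride comparably but is not consumed by base. The SNAr with potassium linaloolate 6 can then be forced (THF/DMF, 18-crown-6, up to 50 °C) to give 4-bromo-2-{[(3R)-3,7-dimethylocta-1,6-dien-3-yl]oxy}-5-(methoxymethoxy)benzonitrile F2. i-Bu2AlH in toluene at −78 °C should stop at the N-(diisobutylalumanyl)aldimine F3, which is hydrolysed without isolation (aqueous potassium sodium tartrate, then wet silica gel) to aldehyde 7, where the route is rejoined.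

Step 6. The two alkenes may react at different rates and the carbon radicals may be reduced to C–H instead of being oxygenated, leaving partly hydrated and saturated material. The fallback is an ionic Markovnikov hydration and sets out from 11. Hg(OAc)2 in THF/H2O should add to both alkenes, with water entering at the benzylic C4 and at the tertiary side-chain carbon, to give the bis(acetoxymercurio) diol F8. NaBH4 in aqueous NaOH, added to the same flask, replaces both C–Hg bonds by C–H and the route is rejoined at 13.

Further compounds
F1 | step 3 | 4-bromo-2-fluoro-5-(methoxymethoxy)benzonitrile | COCOc1cc(C#N)c(F)cc1Br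
F2 | step 3 | 4-bromo-2-{[(3R)-3,7-dimethylocta-1,6-dien-3-yl]oxy}-5-(methoxymethoxy)benzonitrile | CC(C)=CCC[C@](C)(C=C)Oc1cc(Br)c(OCOC)cc1C#N
F3 | step 3 | N-(diisobutylalumanyl)-1-(4-bromo-2-{[(3R)-3,7-dimethylocta-1,6-dien-3-yl]oxy}-5-(methoxymethoxy)phenyl)methanimine (formed in the flask) | CC(C)=CCC[C@](C)(C=C)Oc1cc(Br)c(OCOC)cc1C=N[Al](CC(C)C)CC(C)C
F4 | step 5 | 1-bromo-5-{[(3R)-5-(3,3-dimethyloxiran-2-yl)-3-methylpent-1-en-3-yl]oxy}-4-ethenyl-2-(methoxymethoxy)benzene (epimers at the oxirane carbon) | CC1(C)OC1CC[C@](C)(C=C)Oc2cc(Br)c(OCOC)cc2C=C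
F5 | step 5 | (2R)-7-bromo-2-[2-(3,3-dimethyloxiran-2-yl)ethyl]-6-(methoxymethoxy)-2-methyl-2H-chromene (epimers at the oxirane carbon) | CC1(C)OC1CC[C@]2(C)C=Cc3cc(OCOC)c(Br)cc3O2
F6 | step 5 | 5-[(2R)-7-bromo-6-(methoxymethoxy)-2-methyl-2H-chromen-2-yl]-2-methylpentan-2-ol | CC(C)(O)CCC[C@]1(C)C=Cc2cc(OCOC)c(Br)cc2O1
F7 | step 5 | 5-[(2R)-7-bromo-4-hydroperoxy-6-(methoxymethoxy)-2-methyl-3,4-dihydro-2H-chromen-2-yl]-2-methylpentan-2-ol (C4 epimers; formed in the flask) | CC(C)(O)CCC[C@]1(C)CC(OO)c2cc(OCOC)c(Br)cc2O1
F8 | step 6 | (2R)-3-(acetoxymercurio)-2-[3-(acetoxymercurio)-4-hydroxy-4-methylpentyl]-7-bromo-6-(methoxymethoxy)-2-methyl-3,4-dihydro-2H-chromen-4-ol (formed in the flask) | CC(C)(O)C([Hg]OC(C)=O)CC[C@]1(C)C([Hg]OC(C)=O)C(O)c2cc(OCOC)c(Br)cc2O1
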